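**Plan**
- Retrosynthesis: the pyran O1–C2 bond is cut first (retro-oxa-6π, then tautomerisation back). Because the benzene ring carries a para pair of hydroxyls at C5/C8 and the pyran ring a C3=C4 double bond, the chromene is an isomer of the 2-hydroxy-3-prenyl-1,4-benzoquinone 12.
- Quinone 12 is traced to phenol 11, whose C8/C8a oxygens are tied in a methylenedioxy bridge. The C6–acyl and C4a–C4 (prenyl) bonds are then cut back to arene 4 and aldehyde 1.
- Forward: the benzene ring is bought in 1. Dakin-type oxidation and MOM protection give 4, and two directed ortho-metalations join first the prenyl chain, then the 3-phenylpropanoyl chain.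
- MOM removal and oxidative unmasking give 12, and the pyran ring is closed last.
- Stereochemistry: the target has no stereocentre and its only non-aromatic alkene is endocyclic, so nothing has to be set.

Key step: step 7

Remark: the target is a single achiral compound, so no asymmetric step is needed. Chromene numbering (O1, C2–C4, C4a, C5–C8, C8a) is used for ring positions in the later intermediates.

**Step 1**
Reactants: 1 7-methoxy-1,3-benzodioxole-5-carbaldehyde (5-methoxypiperonal)
Product: 3 7-methoxy-1,3-benzodioxol-5-ol, via aryl formate 2 (not isolated)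
Conditions: mCPBA, CH2Cl2, 0 °C → rt; then K2CO3 (cat.), MeOH, rt
Reagents that add atoms: 3-chloroperoxybenzoic acid (mCPBA), OOC(=O)c1cccc(Cl)c1
Why: Baeyer–Villiger (Dakin-type) oxidation, in which the electron-rich aryl group with a para oxygen migrates to give the formate, which catalytic carbonate in methanol transesterifies to the phenol.

**Step 2**
Reactants: 3 7-methoxy-1,3-benzodioxol-5-ol
Product: 4 7-methoxy-5-(methoxymethoxy)-1,3-benzodioxole
Conditions: MOMCl, i-Pr2NEt, CH2Cl2, 0 °C → rt
Reagents that add atoms: chloromethyl methyl ether (MOMCl), COCCl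
Why: O-alkylation of the phenol with the reactive α-chloro ether installs a MOM acetal that directs both later metalations and comes off under mild acid.

**Step 3**
Reactants: 4 7-methoxy-5-(methoxymethoxy)-1,3-benzodioxole; 5 1-bromo-3-methylbut-2-ene (prenyl bromide)
Product: 7 7-methoxy-5-(methoxymethoxy)-4-(3-methylbut-2-en-1-yl)-1,3-benzodioxole, via aryllithium 6 (not isolated)
Conditions: n-BuLi, THF, −78 → 0 °C; CuBr·SMe2, −78 °C; then 5, −78 °C → rt
Reagents that add atoms: prenyl bromide 5, CC(C)=CCBr
Why: Directed ortho-metalation should take the ring hydrogen at C4, which lies between the MOM ether and the ring-constrained dioxole oxygen and is more acidic and less hindered than the hydrogen between OMOM and OMe (1,3-benzodioxoles lithiate faster than anisoles), and the arylcopper formed on transmetalation couples with prenyl bromide at its primary carbon (SN2, not SN2′ allylation).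

**Step 4**
Reactants: 7 7-methoxy-5-(methoxymethoxy)-4-(3-methylbut-2-en-1-yl)-1,3-benzodioxole; 8 N-methoxy-N-methyl-3-phenylpropanamide
Product: 10 1-[4-methoxy-6-(methoxymethoxy)-7-(3-methylbut-2-en-1-yl)-1,3-benzodioxol-5-yl]-3-phenylpropan-1-one, via aryllithium 9 (not isolated)
Conditions: n-BuLi, TMEDA, THF, −20 → 0 °C; then 8, −78 → 0 °C; then H2O
Reagents that add atoms: N-methoxy-N-methyl-3-phenylpropanamide 8, CON(C)C(=O)CCc1ccccc1
Why: A second directed ortho-metalation can only take the last ring hydrogen, flanked by OMOM and OMe, and the Weinreb ketone synthesis stops at the ketone because the chelated tetrahedral adduct survives until the aqueous quench; n-BuLi/TMEDA at low temperature favours this doubly activated ring position over the benzylic-allylic CH2 of the prenyl group.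

**Step 5**
Reactants: 10 1-[4-methoxy-6-(methoxymethoxy)-7-(3-methylbut-2-en-1-yl)-1,3-benzodioxol-5-yl]-3-phenylpropan-1-one
Product: 11 1-[6-hydroxy-4-methoxy-7-(3-methylbut-2-en-1-yl)-1,3-benzodioxol-5-yl]-3-phenylpropan-1-one
Conditions: conc. HCl (cat.), MeOH, rt → 40 °C
Reagents that add atoms: none
Why: Acid-catalysed acetal exchange removes the MOM group, which is especially labile ortho to a ketone, while the methylene acetal, the aryl methyl ether and the trisubstituted alkene should tolerate catalytic HCl in methanol at this temperature.

**Step 6**
Reactants: 11 1-[6-hydroxy-4-methoxy-7-(3-methylbut-2-en-1-yl)-1,3-benzodioxol-5-yl]-3-phenylpropan-1-one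
Product: 12 2-hydroxy-6-methoxy-3-(3-methylbut-2-en-1-yl)-5-(3-phenylpropanoyl)cyclohexa-2,5-diene-1,4-dione
Conditions: PhI(OAc)2, MeCN/H2O (3:1), 0 °C
Reagents that add atoms: water, O
Why: Hypervalent-iodine oxidative dealkylation of a para-alkoxyphenol to a para-benzoquinone, in which water captures the phenoxenium ion at the para carbon (the dioxole carbon next to C–OMe; both ortho positions are carbon-substituted), the hemiketal collapses to the second carbonyl, and the aryloxymethanol left on the neighbouring oxygen loses formaldehyde to unveil the hydroxyl beside the prenyl group.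

**Step 7**
Reactants: 12 2-hydroxy-6-methoxy-3-(3-methylbut-2-en-1-yl)-5-(3-phenylpropanoyl)cyclohexa-2,5-diene-1,4-dione
Product: 14 Flemistrictin D (1-(5,8-dihydroxy-7-methoxy-2,2-dimethyl-2H-chromen-6-yl)-3-phenylpropan-1-one), via ortho-quinone methide 13 (not isolated)
Conditions: pyridine (degassed), 100 °C, Ar; work-up EtOAc / aq. Na2S2O4
Reagents that add atoms: none
Why: In hot pyridine the hydroxyquinone equilibrates with its 4-hydroxy-1,2-quinone tautomer, and a base-mediated vinylogous enolisation moves one proton of the prenyl CH2 (future C4) to the C8 oxygen, giving ortho-quinone methide 13 with a carbonyl at C8a and an exocyclic 1-oxatriene O=C8a–C4a=C4–C3=C2. Thermal disrotatory oxa-6π electrocyclisation of this oxatriene joins the C8a oxygen to C2 and closes the six-membered pyran ring, driven by aromatisation of the carbocycle to the 5,8-hydroquinone, so the step is redox-neutral. The closest known reactions are the pyridine- or amine-promoted isomerisation of prenyl-1,4-benzoquinones to chromenols and the conversion of lapachol-type 2-hydroxy-3-prenylquinones into 2H-pyrans through quinone methides. No stereocentre is formed, because C2 carries two methyl groups. The selectivity needed is closure through the C8a oxygen and not the C5 oxygen: the C5 oxygen is held as donor of a resonance-assisted hydrogen bond to the C6 acyl carbonyl in 13 and in the product, the same bias that sends chromene annulations of 2,4-dihydroxyaryl ketones to the non-chelated oxygen, and the proton shifts that interconvert the two possible quinone methides are fast, so the chelated pathway should be the one drained. The fully substituted quinone ring offers no open site for conjugate addition, and pyridine is too weak a nucleophile to displace the C7 methoxy group.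

**Compound list**
1 | 7-methoxy-1,3-benzodioxole-5-carbaldehyde (5-methoxypiperonal) | COc1cc(C=O)cc2OCOc12 | starting material
2 | 7-methoxy-1,3-benzodioxol-5-yl formate | COc1cc(OC=O)cc2OCOc12 | intermediate
3 | 7-methoxy-1,3-benzodioxol-5-ol | COc1cc(O)cc2OCOc12 | intermediate
4 | 7-methoxy-5-(methoxymethoxy)-1,3-benzodioxole | COc1cc(OCOC)cc2OCOc12 | intermediate
5 | 1-bromo-3-methylbut-2-ene (prenyl bromide) | CC(C)=CCBr | starting material
6 | [7-methoxy-5-(methoxymethoxy)-1,3-benzodioxol-4-yl]lithium | COc1cc(OCOC)c([Li])c2OCOc12 | intermediate
7 | 7-methoxy-5-(methoxymethoxy)-4-(3-methylbut-2-en-1-yl)-1,3-benzodioxole | COc1cc(OCOC)c(CC=C(C)C)c2OCOc12 | intermediate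
8 | N-methoxy-N-methyl-3-phenylpropanamide | CON(C)C(=O)CCc1ccccc1 | starting material
9 | [4-methoxy-6-(methoxymethoxy)-7-(3-methylbut-2-en-1-yl)-1,3-benzodioxol-5-yl]lithium | COc1c([Li])c(OCOC)c(CC=C(C)C)c2OCOc12 | intermediate
10 | 1-[4-methoxy-6-(methoxymethoxy)-7-(3-methylbut-2-en-1-yl)-1,3-benzodioxol-5-yl]-3-phenylpropan-1-one | COc1c(C(=O)CCc3ccccc3)c(OCOC)c(CC=C(C)C)c2OCOc12 | intermediate
11 | 1-[6-hydroxy-4-methoxy-7-(3-methylbut-2-en-1-yl)-1,3-benzodioxol-5-yl]-3-phenylpropan-1-one | COc1c(C(=O)CCc3ccccc3)c(O)c(CC=C(C)C)c2OCOc12 | intermediate
12 | 2-hydroxy-6-methoxy-3-(3-methylbut-2-en-1-yl)-5-(3-phenylpropanoyl)cyclohexa-2,5-diene-1,4-dione | COC1=C(C(=O)CCc2ccccc2)C(=O)C(CC=C(C)C)=C(O)C1=O | intermediate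
13 | (6Z)-2,5-dihydroxy-3-methoxy-6-(3-methylbut-2-en-1-ylidene)-4-(3-phenylpropanoyl)cyclohexa-2,4-dien-1-one (ortho-quinone methide, side chain syn to the C8a carbonyl) | COC1=C(O)C(=O)/C(=C\C=C(C)C)C(O)=C1C(=O)CCc1ccccc1 | intermediate
14 | Flemistrictin D, 1-(5,8-dihydroxy-7-methoxy-2,2-dimethyl-2H-chromen-6-yl)-3-phenylpropan-1-one (achiral) | COc1c(O)c2c(c(O)c1C(=O)CCc1ccccc1)C=CC(C)(C)O2 | target

**Step count**
Total steps: 7. Longest linear sequence: 7 steps (1 → 14).

**Steps most likely to fail**

1. Step 7. The ring may close through the C5 oxygen instead of the C8a oxygen. The acidic hydroxyquinone may also sit in pyridine as an anion that does not enolise, or the product hydroquinone and unreacted quinone may exchange redox state and stall the isomerisation. The fallback sets out from 12 and changes the oxidation level. DDQ in benzene should abstract hydride from the prenyl CH2, and the neutral C8a hydroxyl (the only hydroxyl present) should close onto the resulting cation or quinone methide with the para-quinone kept, as in the cyclodehydrogenation of lapachol-type quinones. This should give 7-methoxy-2,2-dimethyl-6-(3-phenylpropanoyl)-2H-chromene-5,8-dione F1. Reduction of F1 with aqueous Na2S2O4 in EtOAc then comes back to the route at 14.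

2. Step 6. The chelated phenol may fail to exchange onto iodine, the iodane may attack the trisubstituted alkene, or the hydroxyquinone may be over-oxidised before isolation. The fallback sets out from 10 and skips step 5. The fully etherified arene is oxidised by outer-sphere electron transfer with ceric ammonium nitrate in MeCN/H2O at 0 °C, the classical oxidative dealkylation of para-dialkoxyarenes. The only para O/O pair of 10 is OMOM/dioxole oxygen, so the same quinone should result and the route is rejoined at 12. This detour makes no compound outside the list (F0).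

3. Step 3. Metalation may take the ring hydrogen between OMOM and OMe instead of the one next to the dioxole oxygen, which would put the prenyl group on the carbon meant for the acyl chain. The fallback sets out from 4 and inverts the order of the two C–C bond formations. The aryllithium is trapped with 3-phenylpropanal at −78 °C to give 1-[4-methoxy-6-(methoxymethoxy)-1,3-benzodioxol-5-yl]-3-phenylpropan-1-ol F2 (racemic). Two equivalents of n-BuLi then form the alkoxide and lithiate the one remaining ring hydrogen, between OMOM and the dioxole oxygen. Transmetalation with CuBr·SMe2 and coupling with 5 gives 1-[4-methoxy-6-(methoxymethoxy)-7-(3-methylbut-2-en-1-yl)-1,3-benzodioxol-5-yl]-3-phenylpropan-1-ol F3 (racemic). Dess–Martin oxidation of F3 removes the stereocentre and comes back to the route at 10.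

**Further compounds**
F1 | step 7 | 7-methoxy-2,2-dimethyl-6-(3-phenylpropanoyl)-2H-chromene-5,8-dione | COC1=C(C(=O)CCc2ccccc2)C(=O)C2=C(OC(C)(C)C=C2)C1=O
F0 | step 6 | none | none
F2 | step 3 | 1-[4-methoxy-6-(methoxymethoxy)-1,3-benzodioxol-5-yl]-3-phenylpropan-1-ol (racemic) | COc1c(C(O)CCc3ccccc3)c(OCOC)cc2OCOc12
F3 | step 3 | 1-[4-methoxy-6-(methoxymethoxy)-7-(3-methylbut-2-en-1-yl)-1,3-benzodioxol-5-yl]-3-phenylpropan-1-ol (racemic) | COc1c(C(O)CCc3ccccc3)c(OCOC)c(CC=C(C)C)c2OCOc12
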